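**Plan**

- Numbering (lignan): C7 = CH–O bearing the guaiacyl ring, C8 = acetoxy bridgehead, C9 = OCH2 on C8; C7', C8', C9' are the same positions in the veratryl half. Ring A = O–C7–C8–C8'–C9', ring B = O–C7'–C8'–C8–C9.
- Retrosynthesis: the phenol and the C8 acetate are unmasked last. Ring A is cut at O–C9' (lactol reduction). Ring B is a 2-aryl oxolane whose C8' carries the one-carbon arm C9'; it is cut at C7'–C8' and redrawn as a 2-aryl-4,5-dihydro-1,3-dioxepine in which C9' is an enol ether carbon. That ring is cut at the veratraldehyde acetal and at C8'=C9' (epoxide isomerisation), and the epoxy carbinol at C7–C8 (O-benzylvanillin plus 2-butyne-1,4-diol).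
- Forward: C7–C8 bond, epoxide, inversion at C7, seven-membered acetal, enol ether, ring B by ring contraction, ring A by lactol formation and reduction, acetate, free phenol.
- Stereochemistry: the Ti–tartrate kinetic-resolution epoxidation fixes C8 and selects C7. It gives the erythro epoxy alcohol, whereas an aryl group cis to the C8 oxygen in ring A needs the threo one, so C7 is inverted by a Mitsunobu reaction. C7' and C8' arise in the ring contraction under control of C8; C8' is then adjusted by epimerisation, with the cis-fused lactol as sink.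

Key step: step 11

Remark: 4-(benzyloxy)-3-methoxybenzaldehyde (3) is taken as a purchased compound (otherwise one benzylation from vanillin).

**Step 1**
Reactants: 1 2-butyne-1,4-diol
Product: 2 1,4-bis(triethylsilyloxy)but-2-yne
Conditions: Et3SiCl (2.2 equiv), imidazole, CH2Cl2, 0 °C to rt
Reagents that add atoms: chlorotriethylsilane, CC[Si](Cl)(CC)CC
Why: Imidazole-promoted O-silylation of both primary hydroxyls; triethylsilyl ethers survive the organometallic and epoxidation steps and can later be removed without touching a tert-butyldimethylsilyl ether.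

**Step 2**
Reactants: 2 1,4-bis(triethylsilyloxy)but-2-yne; 3 4-(benzyloxy)-3-methoxybenzaldehyde
Product: 6 rac-(E)-1-[4-(benzyloxy)-3-methoxyphenyl]-4-(triethylsilyloxy)-2-[(triethylsilyloxy)methyl]but-2-en-1-ol, via alkenylzirconocene chloride 4 (not isolated), via alkenyl(methyl)zinc 5 (not isolated)
Conditions: Cp2Zr(H)Cl, CH2Cl2, rt; Me2Zn, toluene, −65 °C; then 3, 0 °C; aq NH4Cl
Reagents that add atoms: none
Why: syn-Hydrozirconation of the symmetrical alkyne places H and Zr cis (so the two CH2O arms end cis, as the later seven-membered acetal requires), and Zr-to-Zn transmetalation followed by 1,2-addition of the alkenylzinc to the aldehyde forms C7–C8; C7 is formed as the racemate.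

**Step 3**
Reactants: 6 racemic allylic alcohol
Product: 7 (S)-[4-(benzyloxy)-3-methoxyphenyl]{(2S,3S)-2,3-bis[(triethylsilyloxy)methyl]oxiran-2-yl}methanol (erythro epoxy alcohol; 7S,8S,8'S)
Conditions: Ti(OiPr)4 (10 mol %), L-(+)-diisopropyl tartrate (15 mol %), t-BuOOH (0.55 equiv, decane), 4 Å sieves, CH2Cl2, −20 °C; stopped near half conversion
Reagents that add atoms: tert-butyl hydroperoxide, CC(C)(C)OO
Why: Sharpless kinetic-resolution epoxidation: with L-(+)-tartrate the (S)-carbinol is the fast-reacting enantiomer and receives oxygen on the tartrate-selected alkene face, which sets C8 and C8' (both S) and selects C7 (S) as the erythro epoxy alcohol; the unreacted (R)-alcohol is removed by chromatography, and the erythro relationship is corrected at C7 in step 4.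

**Step 4**
Reactants: 7 erythro epoxy alcohol
Product: 8 (R)-[4-(benzyloxy)-3-methoxyphenyl]{(2S,3S)-2,3-bis[(triethylsilyloxy)methyl]oxiran-2-yl}methyl 4-nitrobenzoate
Conditions: 4-nitrobenzoic acid, PPh3, DIAD, toluene, 0 °C to rt
Reagents that add atoms: 4-nitrobenzoic acid, OC(=O)c1ccc(cc1)[N+](=O)[O-]
Why: Mitsunobu reaction: the C7 oxyphosphonium ion is displaced by 4-nitrobenzoate with inversion (SN2), turning the erythro into the threo epoxy carbinol that ring A needs for an aryl group cis to the C8 oxygen; the electron-poor oxirane carbon next to C7 should suppress ionisation of the benzylic centre.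

**Step 5**
Reactants: 8 threo 4-nitrobenzoate
Product: 9 (R)-[4-(benzyloxy)-3-methoxyphenyl]{(2S,3S)-2,3-bis[(triethylsilyloxy)methyl]oxiran-2-yl}methanol (threo epoxy alcohol; 7R,8S,8'S)
Conditions: K2CO3 (0.2 equiv), MeOH, 0 °C
Reagents that add atoms: none
Why: Base-catalysed transesterification of the activated aryl ester with methanol releases the C7 alcohol with retention; the triethylsilyl ethers and the epoxide tolerate brief carbonate/methanol at 0 °C.

**Step 6**
Reactants: 9 threo epoxy alcohol
Product: 10 C7 O-tert-butyldimethylsilyl ether of 9 (carbinol carbon R; oxirane geometry unchanged, CIP 2R,3S)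
Conditions: t-BuMe2SiOTf, 2,6-lutidine, CH2Cl2, −78 °C
Reagents that add atoms: tert-butyldimethylsilyl triflate, CC(C)(C)[Si](C)(C)OS(=O)(=O)C(F)(F)F
Why: Silylation of the hindered secondary alcohol with a silyl triflate and a hindered pyridine base at low temperature, conditions under which the epoxide survives; the C7 oxygen must be blocked so that step 9 cannot form the six-membered C7/C9 acetal.

**Step 7**
Reactants: 10 tris-silyl ether
Product: 11 [(2R,3S)-2-{(R)-[4-(benzyloxy)-3-methoxyphenyl][(tert-butyldimethylsilyl)oxy]methyl}oxirane-2,3-diyl]dimethanol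
Conditions: HF·pyridine, pyridine, THF, 0 °C
Reagents that add atoms: none
Why: Fluoride-mediated desilylation in buffered medium: primary triethylsilyl ethers are cleaved much faster than the hindered secondary tert-butyldimethylsilyl ether, and buffered HF·pyridine does not open the epoxide.

**Step 8**
Reactants: 12 3,4-dimethoxybenzaldehyde (veratraldehyde)
Product: 13 4-(dimethoxymethyl)-1,2-dimethoxybenzene
Conditions: HC(OMe)3, pyridinium p-toluenesulfonate (cat.), MeOH, 50 °C; Et3N; distillation
Reagents that add atoms: trimethyl orthoformate, COC(OC)OC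
Why: Acid-catalysed acetalisation of the aldehyde with the orthoester as methanol donor and water scavenger.

**Step 9**
Reactants: 11 epoxy diol; 13 veratraldehyde dimethyl acetal
Product: 14 (1R,7S)-1-{(R)-[4-(benzyloxy)-3-methoxyphenyl][(tert-butyldimethylsilyl)oxy]methyl}-4-(3,4-dimethoxyphenyl)-3,5,8-trioxabicyclo[5.1.0]octane (both C4 epimers)
Conditions: pyridinium p-toluenesulfonate (10 mol %), 5 Å sieves, CH2Cl2, rt
Reagents that add atoms: none
Why: Acid-catalysed transacetalisation: the two hydroxymethyl groups are held cis on the oxirane and close the seven-membered 1,3-dioxepane by exchange at the acetal carbon, the pyridinium salt being too weak an acid to open the epoxide; the new acetal carbon forms as both epimers, which converge in step 11.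

**Step 10**
Reactants: 14 bicyclic epoxy acetal
Product: 16 (5S)-5-{(R)-[4-(benzyloxy)-3-methoxyphenyl][(tert-butyldimethylsilyl)oxy]methyl}-2-(3,4-dimethoxyphenyl)-5-[(trimethylsilyl)oxy]-4,5-dihydro-1,3-dioxepine (both C2 epimers), via lithium alkoxide 15 (not isolated)
Conditions: LiN(iPr)2 (3 equiv), THF, −78 to 0 °C; then Me3SiCl, Et3N, −78 °C to rt
Reagents that add atoms: chlorotrimethylsilane, C[Si](C)(C)Cl
Why: Lithium amide-induced isomerisation of an epoxide to an allylic alkoxide (β-elimination): removal of an oxygen-activated hydrogen at C9' cleaves the C8'–O bond and gives the C8'=C9' enol ether while the C8–O bond and the C8 configuration are untouched, abstraction at C9 being hindered by the quaternary C8 and the silylated C7 arm, and the tertiary lithium alkoxide is silylated in the same flask.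

**Step 11**
Reactants: 16 dihydrodioxepine
Product: 18 (2S,3R,4S)-4-{(R)-[4-(benzyloxy)-3-methoxyphenyl][(tert-butyldimethylsilyl)oxy]methyl}-2-(3,4-dimethoxyphenyl)-4-[(trimethylsilyl)oxy]oxolane-3-carbaldehyde, via C8'-epimeric aldehyde 17 (not isolated)
Conditions: Me3SiOTf (0.2 equiv), CH2Cl2, −78 °C; then DBU (0.5 equiv), −78 to 0 °C
Reagents that add atoms: none
Why: Me3SiOTf ionises the acetal at the C7'–O bond to the enol oxygen, giving a veratryl-stabilised oxocarbenium ion that stays tethered through O–C9–C8 to the (Z)-silyl enol ether, whose carbon C8' then attacks C7' to form the C7'–C8' bond and free C9' as the aldehyde (a Petasis–Ferrier-type 1,3 O-to-C rearrangement, known for 2-aryl-4,5-dihydro-1,3-dioxepines). Ring B closes in a 5-(enolexo)-endo-trig mode, which oxocarbenium ions undergo readily, and the seven-membered ring is thereby contracted to the oxolane. C8' is controlled by C8: allylic 1,3-strain with the cis enol oxygen keeps the small silyloxy group in the enol plane and the bulky C7 arm anti to the forming bond, so the formyl group first ends cis to the C8 silyloxy group. C7' is set under kinetic control at −78 °C, where collapse of the contact ion pair should give the 7',8'-cis oxolane with the aryl group on the ring face opposite to the C7 arm, the configuration the target has at C7'; the acetal stereocentre is erased on ionisation, so both epimers of 16 converge on 17. DBU then neutralises the acid and equilibrates only the enolisable C8', which relieves the all-cis arrangement and places the formyl group trans to the aryl group and cis to the C7 arm (18). The step needs carbon–carbon bond formation to outrun return at oxygen and capture by the C8 oxygen, which the tight ion pair and the silyl cap on that oxygen should secure, and it needs the acid to be quenched cold so that C7' is not equilibrated.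

**Step 12**
Reactants: 18 ring B aldehyde
Product: 19 (7R,8S,7'S,8'R)-4-(benzyloxy)-3,3',4'-trimethoxy-7,9':7',9-diepoxylignane-8,9'-diol (cis-fused lactol; both C9' anomers)
Conditions: HF·pyridine, THF, 0 °C to rt
Reagents that add atoms: none
Why: Fluoride removes both silyl groups under non-basic conditions (so the β-hydroxy aldehyde is not exposed to retro-aldol cleavage), and the free C7 hydroxyl adds to the cis formyl group to close ring A as the five-membered lactol (5-exo-trig hemiacetalisation), which only the C8' epimer with the formyl group cis to the C7 arm can do; C9' forms as both anomers and loses its stereogenicity in step 13.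

**Step 13**
Reactants: 19 lactol
Product: 20 (7R,8S,7'S,8'R)-4-(benzyloxy)-3,3',4'-trimethoxy-7,9':7',9-diepoxylignan-8-ol
Conditions: Et3SiH, BF3·OEt2, CH2Cl2, −78 to −30 °C
Reagents that add atoms: none
Why: Ionic reduction of a lactol: BF3 ionises the C9' hydroxyl to the cyclic oxocarbenium ion and Et3SiH delivers hydride, a standard lactol-to-cyclic-ether reduction in the furofuran series; the low temperature keeps the two benzylic ethers from ionising.

**Step 14**
Reactants: 20 tertiary alcohol
Product: 21 (7R,8S,7'S,8'R)-4-(benzyloxy)-3,3',4'-trimethoxy-7,9':7',9-diepoxylignan-8-yl acetate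
Conditions: Ac2O, Et3N, 4-(dimethylamino)pyridine, CH2Cl2, rt to 40 °C
Reagents that add atoms: acetic anhydride, CC(=O)OC(C)=O
Why: Nucleophilic catalysis by 4-(dimethylamino)pyridine (Steglich-type acylation) acetylates the only free hydroxyl, the tertiary bridgehead alcohol at C8.

**Step 15**
Reactants: 21 benzyl ether acetate
Product: 22 (7R,8S,7'S,8'R)-8-acetoxy-3,3',4'-trimethoxy-7,9':7',9-diepoxylignan-4-ol (target, CNP0107105.1)
Conditions: H2 (1 atm), Pd/C, EtOAc, rt
Reagents that add atoms: none
Why: Hydrogenolysis of the aryl benzyl ether over palladium is much faster than cleavage of the dialkyl benzylic C–O bonds of the furofuran when the reaction is stopped after uptake of one equivalent of hydrogen, and it leaves the tertiary acetate untouched.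

**Compound list**

1 | 2-butyne-1,4-diol | OCC#CCO | starting material
2 | 1,4-bis(triethylsilyloxy)but-2-yne | CC[Si](CC)(CC)OCC#CCO[Si](CC)(CC)CC | intermediate
3 | 4-(benzyloxy)-3-methoxybenzaldehyde | COc1cc(C=O)ccc1OCc1ccccc1 | starting material
4 | chloridobis(cyclopentadienyl)[(E)-1,4-bis(triethylsilyloxy)but-2-en-2-yl]zirconium | Cl[Zr+2]/C(CO[Si](CC)(CC)CC)=C/CO[Si](CC)(CC)CC.c1cc[cH-]c1.c1cc[cH-]c1 | intermediate (not isolated)
5 | [(E)-1,4-bis(triethylsilyloxy)but-2-en-2-yl](methyl)zinc | C[Zn]/C(CO[Si](CC)(CC)CC)=C/CO[Si](CC)(CC)CC | intermediate (not isolated)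
6 | rac-(E)-1-[4-(benzyloxy)-3-methoxyphenyl]-4-(triethylsilyloxy)-2-[(triethylsilyloxy)methyl]but-2-en-1-ol | COc1cc(C(O)/C(CO[Si](CC)(CC)CC)=C/CO[Si](CC)(CC)CC)ccc1OCc1ccccc1 | intermediate
7 | (S)-[4-(benzyloxy)-3-methoxyphenyl]{(2S,3S)-2,3-bis[(triethylsilyloxy)methyl]oxiran-2-yl}methanol (erythro) | COc1cc([C@H](O)[C@]2(CO[Si](CC)(CC)CC)O[C@H]2CO[Si](CC)(CC)CC)ccc1OCc1ccccc1 | intermediate
8 | (R)-[4-(benzyloxy)-3-methoxyphenyl]{(2S,3S)-2,3-bis[(triethylsilyloxy)methyl]oxiran-2-yl}methyl 4-nitrobenzoate | COc1cc([C@@H](OC(=O)c2ccc(cc2)[N+](=O)[O-])[C@]3(CO[Si](CC)(CC)CC)O[C@H]3CO[Si](CC)(CC)CC)ccc1OCc1ccccc1 | intermediate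
9 | (R)-[4-(benzyloxy)-3-methoxyphenyl]{(2S,3S)-2,3-bis[(triethylsilyloxy)methyl]oxiran-2-yl}methanol (threo) | COc1cc([C@@H](O)[C@]2(CO[Si](CC)(CC)CC)O[C@H]2CO[Si](CC)(CC)CC)ccc1OCc1ccccc1 | intermediate
10 | (2R,3S)-2-{(R)-[4-(benzyloxy)-3-methoxyphenyl][(tert-butyldimethylsilyl)oxy]methyl}-2,3-bis[(triethylsilyloxy)methyl]oxirane | COc1cc([C@@H](O[Si](C)(C)C(C)(C)C)[C@]2(CO[Si](CC)(CC)CC)O[C@H]2CO[Si](CC)(CC)CC)ccc1OCc1ccccc1 | intermediate
11 | [(2R,3S)-2-{(R)-[4-(benzyloxy)-3-methoxyphenyl][(tert-butyldimethylsilyl)oxy]methyl}oxirane-2,3-diyl]dimethanol | COc1cc([C@@H](O[Si](C)(C)C(C)(C)C)[C@]2(CO)O[C@H]2CO)ccc1OCc1ccccc1 | intermediate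
12 | 3,4-dimethoxybenzaldehyde (veratraldehyde) | COc1ccc(C=O)cc1OC | starting material
13 | 4-(dimethoxymethyl)-1,2-dimethoxybenzene | COc1ccc(C(OC)OC)cc1OC | intermediate
14 | (1R,7S)-1-{(R)-[4-(benzyloxy)-3-methoxyphenyl][(tert-butyldimethylsilyl)oxy]methyl}-4-(3,4-dimethoxyphenyl)-3,5,8-trioxabicyclo[5.1.0]octane (C4 epimers) | COc1cc([C@@H](O[Si](C)(C)C(C)(C)C)[C@@]23COC(c4ccc(OC)c(OC)c4)OC[C@@H]2O3)ccc1OCc1ccccc1 | intermediate
15 | lithium (5S)-5-{(R)-[4-(benzyloxy)-3-methoxyphenyl][(tert-butyldimethylsilyl)oxy]methyl}-2-(3,4-dimethoxyphenyl)-4,5-dihydro-1,3-dioxepin-5-olate | COc1cc([C@@H](O[Si](C)(C)C(C)(C)C)[C@]2([O-])/C=C\OC(c3ccc(OC)c(OC)c3)OC2)ccc1OCc1ccccc1.[Li+] | intermediate (not isolated)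
16 | (5S)-5-{(R)-[4-(benzyloxy)-3-methoxyphenyl][(tert-butyldimethylsilyl)oxy]methyl}-2-(3,4-dimethoxyphenyl)-5-[(trimethylsilyl)oxy]-4,5-dihydro-1,3-dioxepine (C2 epimers) | COc1cc([C@@H](O[Si](C)(C)C(C)(C)C)[C@]2(O[Si](C)(C)C)/C=C\OC(c3ccc(OC)c(OC)c3)OC2)ccc1OCc1ccccc1 | intermediate
17 | (2S,3S,4S)-4-{(R)-[4-(benzyloxy)-3-methoxyphenyl][(tert-butyldimethylsilyl)oxy]methyl}-2-(3,4-dimethoxyphenyl)-4-[(trimethylsilyl)oxy]oxolane-3-carbaldehyde (formyl cis to aryl and to OSiMe3) | COc1cc([C@@H](O[Si](C)(C)C(C)(C)C)[C@@]2(O[Si](C)(C)C)CO[C@H](c3ccc(OC)c(OC)c3)[C@@H]2C=O)ccc1OCc1ccccc1 | intermediate (not isolated)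
18 | (2S,3R,4S)-4-{(R)-[4-(benzyloxy)-3-methoxyphenyl][(tert-butyldimethylsilyl)oxy]methyl}-2-(3,4-dimethoxyphenyl)-4-[(trimethylsilyl)oxy]oxolane-3-carbaldehyde | COc1cc([C@@H](O[Si](C)(C)C(C)(C)C)[C@@]2(O[Si](C)(C)C)CO[C@H](c3ccc(OC)c(OC)c3)[C@H]2C=O)ccc1OCc1ccccc1 | intermediate
19 | (7R,8S,7'S,8'R)-4-(benzyloxy)-3,3',4'-trimethoxy-7,9':7',9-diepoxylignane-8,9'-diol (C9' anomers) | COc1cc([C@H]2OC(O)[C@@H]3[C@@H](c4ccc(OC)c(OC)c4)OC[C@]23O)ccc1OCc1ccccc1 | intermediate
20 | (7R,8S,7'S,8'R)-4-(benzyloxy)-3,3',4'-trimethoxy-7,9':7',9-diepoxylignan-8-ol | COc1cc([C@H]2OC[C@@H]3[C@@H](c4ccc(OC)c(OC)c4)OC[C@]23O)ccc1OCc1ccccc1 | intermediate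
21 | (7R,8S,7'S,8'R)-4-(benzyloxy)-3,3',4'-trimethoxy-7,9':7',9-diepoxylignan-8-yl acetate | COc1cc([C@H]2OC[C@@H]3[C@@H](c4ccc(OC)c(OC)c4)OC[C@]23OC(C)=O)ccc1OCc1ccccc1 | intermediate
22 | (7R,8S,7'S,8'R)-8-acetoxy-3,3',4'-trimethoxy-7,9':7',9-diepoxylignan-4-ol | COc1cc([C@H]2OC[C@@H]3[C@@H](c4ccc(OC)c(OC)c4)OC[C@]23OC(C)=O)ccc1O | target

**Count**

Total steps: 15. Longest linear sequence: 14 (steps 1–7 and 9–15 from 2-butyne-1,4-diol); step 8 is a one-step side branch.

**Steps most likely to fail**

1. Step 11 (ring contraction and C8' adjustment). What may go wrong: the ion pair may collapse at oxygen, or the oxocarbenium ion may be captured by the C8 silyl ether oxygen, instead of forming the C–C bond. The kinetic preference at C7' may be lost if the mixture warms before the acid is quenched. The C8 silyloxy group may be lost by β-elimination from the enolate during the DBU equilibration. Fallback for the last and most likely failure, from 17 to 19: the contraction is quenched cold with Et3N and the kinetic aldehyde 17 is isolated. NaClO2/NaH2PO4/2-methyl-2-butene would oxidise it to the silylated carboxylic acid F1, and HF·pyridine would give the dihydroxy acid F2. Activation with 2,4,6-trichlorobenzoyl chloride, Et3N and 4-(dimethylamino)pyridine (Yamaguchi conditions) would epimerise C8' through the activated acyl species and let only the cis isomer close onto the C7 hydroxyl, giving the cis-fused γ-lactone F3. i-Bu2AlH at −78 °C would reduce F3 to lactol 19. The epimerisation is thus moved to the acid oxidation level, where the lactone is the sink and no β-silyloxy aldehyde enolate is formed.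

2. Step 10 (epoxide to enol ether). What may go wrong: the amide base may abstract a hydrogen at C9 instead of C9' (opening the C8–O bond and destroying the C8 stereocentre), or attack the benzylidene-type acetal. Fallback from 14 to 16: (PhSe)2/NaBH4 in EtOH would open the epoxide by SN2 attack at the less hindered C8', giving the trans hydroxy selenide F4 with the tertiary C8 hydroxyl intact. H2O2/pyridine would give the selenoxide F5, whose syn-elimination can only run towards C9' because C8 carries no hydrogen, giving the tertiary alcohol F6 with the C8'=C9' enol ether. N-(trimethylsilyl)imidazole would silylate F6 to 16.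

3. Step 4 (Mitsunobu inversion). What may go wrong: at this hindered, electron-rich benzylic carbinol the ester may form with partial retention (acyl transfer) or through an ionised intermediate, which would erode the threo purity at C7. Fallback from 6 to 9, inverting the epoxide instead of the carbinol: kinetic resolution of 6 with D-(−)-diisopropyl tartrate would give the enantiomeric erythro epoxy alcohol F7 (7R,8R,8'R). Boc2O with 4-(dimethylamino)pyridine would give the tert-butyl carbonate F8. With BF3·OEt2 at −78 °C the carbonate carbonyl would open the epoxide at the tertiary C8 with inversion, giving the cyclic carbonate F9 with a free C8' hydroxyl, and MsCl/Et3N would give the mesylate F10. K2CO3/MeOH would cleave the carbonate, and the C8 alkoxide would displace the mesylate with inversion at C8'. The oxirane is thereby rebuilt on the opposite face with C7 untouched, which is 9.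

**Further compounds**

F1 | step 11 | (2S,3S,4S)-4-{(R)-[4-(benzyloxy)-3-methoxyphenyl][(tert-butyldimethylsilyl)oxy]methyl}-2-(3,4-dimethoxyphenyl)-4-[(trimethylsilyl)oxy]oxolane-3-carboxylic acid | COc1cc([C@@H](O[Si](C)(C)C(C)(C)C)[C@@]2(O[Si](C)(C)C)CO[C@H](c3ccc(OC)c(OC)c3)[C@@H]2C(O)=O)ccc1OCc1ccccc1
F2 | step 11 | (2S,3S,4S)-4-{(R)-[4-(benzyloxy)-3-methoxyphenyl](hydroxy)methyl}-2-(3,4-dimethoxyphenyl)-4-hydroxyoxolane-3-carboxylic acid | COc1cc([C@@H](O)[C@@]2(O)CO[C@H](c3ccc(OC)c(OC)c3)[C@@H]2C(O)=O)ccc1OCc1ccccc1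
F3 | step 11 | (7R,8S,7'S,8'R)-4-(benzyloxy)-8-hydroxy-3,3',4'-trimethoxy-7,9':7',9-diepoxylignan-9'-one (cis-fused γ-lactone) | COc1cc([C@H]2OC(=O)[C@@H]3[C@@H](c4ccc(OC)c(OC)c4)OC[C@]23O)ccc1OCc1ccccc1
F4 | step 10 | trans-5-{(R)-[4-(benzyloxy)-3-methoxyphenyl][(tert-butyldimethylsilyl)oxy]methyl}-2-(3,4-dimethoxyphenyl)-6-(phenylselanyl)-1,3-dioxepan-5-ol | COc1cc([C@@H](O[Si](C)(C)C(C)(C)C)[C@]2(O)[C@H]([Se]c3ccccc3)COC(c3ccc(OC)c(OC)c3)OC2)ccc1OCc1ccccc1
F5 | step 10 | selenoxide of F4 | COc1cc([C@@H](O[Si](C)(C)C(C)(C)C)[C@]2(O)[C@H]([Se](=O)c3ccccc3)COC(c3ccc(OC)c(OC)c3)OC2)ccc1OCc1ccccc1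
F6 | step 10 | (5S)-5-{(R)-[4-(benzyloxy)-3-methoxyphenyl][(tert-butyldimethylsilyl)oxy]methyl}-2-(3,4-dimethoxyphenyl)-4,5-dihydro-1,3-dioxepin-5-ol | COc1cc([C@@H](O[Si](C)(C)C(C)(C)C)[C@]2(O)/C=C\OC(c3ccc(OC)c(OC)c3)OC2)ccc1OCc1ccccc1
F7 | step 4 | (R)-[4-(benzyloxy)-3-methoxyphenyl]{(2R,3R)-2,3-bis[(triethylsilyloxy)methyl]oxiran-2-yl}methanol (enantiomer of 7) | COc1cc([C@@H](O)[C@@]2(CO[Si](CC)(CC)CC)O[C@@H]2CO[Si](CC)(CC)CC)ccc1OCc1ccccc1
F8 | step 4 | tert-butyl carbonate of F7 | COc1cc([C@@H](OC(=O)OC(C)(C)C)[C@@]2(CO[Si](CC)(CC)CC)O[C@@H]2CO[Si](CC)(CC)CC)ccc1OCc1ccccc1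
F9 | step 4 | 5-[4-(benzyloxy)-3-methoxyphenyl]-4-[1-hydroxy-2-(triethylsilyloxy)ethyl]-4-[(triethylsilyloxy)methyl]-1,3-dioxolan-2-one (carbonate across O7 and O8, C8–O inverted) | COc1cc([C@H]2OC(=O)O[C@]2(CO[Si](CC)(CC)CC)[C@H](O)CO[Si](CC)(CC)CC)ccc1OCc1ccccc1
F10 | step 4 | C8' methanesulfonate of F9 | COc1cc([C@H]2OC(=O)O[C@]2(CO[Si](CC)(CC)CC)[C@H](OS(C)(=O)=O)CO[Si](CC)(CC)CC)ccc1OCc1ccccc1
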